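The plan cuts the C1–C6 bond of the cyclohexene and reconnects C4 to an oxygen, which turns the carbocycle into a pyranoid glycal. The feature exploited is the chain C7–C1(O)–C2(O)–C3(O)–C4. Quaternary carbinol C1 with its one-carbon arm, followed by the trans C2/C3 oxygens, corresponds to C1–C5 of a 2-alkoxy-D-glucal. One thermal Claisen rearrangement forms C1–C6, breaks O–C4, unmasks C7 as an aldehyde, closes the six-membered carbocycle and passes the sugar C5 configuration to C1. The precursor is a D-glucal with a vinyl group on C5, benzyl ethers on O2 and O3, and a 4-methoxybenzyl (PMB) ether on O4. Both benzoates are added later.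

Key step: step 8

Assumption: carbocycle locants C1–C7 and the α/β labels follow the target name (β is the face of the three hydroxyls); compounds 1–12 carry sugar locants; thioglycoside 1 is taken as a catalogue chemical.

Design remark: only ethers are carried through C6 homologation, anomeric elimination and heating, because a 4-O-acyl group β to the C6 aldehyde is prone to E1cB loss and an allylic ester in the rearranged product could shift or eliminate at the rearrangement temperature.

Step 1
Reactants: 1 phenyl 1-thio-β-D-glucopyranoside; 2 4-methoxybenzaldehyde dimethyl acetal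
Product: 3 phenyl 4,6-O-[(R)-4-methoxybenzylidene]-1-thio-β-D-glucopyranoside
Conditions: 2, camphorsulfonic acid (cat.), MeCN, 50 °C, MeOH removed under reduced pressure
Reagents that add atoms: 4-methoxybenzaldehyde dimethyl acetal (2), COc1ccc(C(OC)OC)cc1
Why: Acid-catalysed transacetalisation under thermodynamic control closes the trans-fused 1,3-dioxane on O4/O6, and the new acetal carbon becomes R because the aryl group settles equatorial.

Step 2
Reactants: 3 phenyl 4,6-O-[(R)-4-methoxybenzylidene]-1-thio-β-D-glucopyranoside; 4 benzyl bromide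
Product: 5 phenyl 2,3-di-O-benzyl-4,6-O-[(R)-4-methoxybenzylidene]-1-thio-β-D-glucopyranoside
Conditions: NaH, BnBr, Bu4NI (cat.), DMF, 0 °C to rt
Reagents that add atoms: benzyl bromide (4), BrCc1ccccc1
Why: Williamson etherification of the two remaining hydroxyls, to which the acetal and the thioglycoside are inert.

Step 3
Reactants: 5 phenyl 2,3-di-O-benzyl-4,6-O-[(R)-4-methoxybenzylidene]-1-thio-β-D-glucopyranoside
Product: 6 phenyl 2,3-di-O-benzyl-4-O-(4-methoxybenzyl)-1-thio-β-D-glucopyranoside
Conditions: iBu2AlH (toluene solution), CH2Cl2, −78 to 0 °C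
Reagents that add atoms: none
Why: Regioselective reductive acetal opening, in which aluminium binds the less hindered O6, the C–O6 bond ionises and hydride quenches the O4-stabilised cation, so PMB stays on O4 and the primary alcohol is freed.

Step 4
Reactants: 6 phenyl 2,3-di-O-benzyl-4-O-(4-methoxybenzyl)-1-thio-β-D-glucopyranoside
Product: 7 phenyl 2,3-di-O-benzyl-4-O-(4-methoxybenzyl)-1-thio-β-D-gluco-hexodialdo-1,5-pyranoside
Conditions: Dess–Martin periodinane, CH2Cl2, 0 °C to rt
Reagents that add atoms: none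
Why: Dess–Martin oxidation is base-free, so C5 is not epimerised, and it spares the sulfide and the benzylic ethers.

Step 5
Reactants: 7 phenyl 2,3-di-O-benzyl-4-O-(4-methoxybenzyl)-1-thio-β-D-gluco-hexodialdo-1,5-pyranoside; 8 methyltriphenylphosphonium bromide
Product: 9 phenyl 2,3-di-O-benzyl-6,7-dideoxy-4-O-(4-methoxybenzyl)-1-thio-β-D-gluco-hept-6-enopyranoside
Conditions: 8, KN(SiMe3)2, THF, 0 °C; then 7, −78 °C to rt
Reagents that add atoms: methyltriphenylphosphonium bromide (8), C[P+](c1ccccc1)(c1ccccc1)c1ccccc1.[Br-]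
Why: Wittig methylenation, in which the unstabilised ylide adds faster than it enolises the aldehyde and the 4-O-PMB ether is too poor a leaving group for β-elimination, so C5 keeps its configuration.

Step 6
Reactants: 9 phenyl 2,3-di-O-benzyl-6,7-dideoxy-4-O-(4-methoxybenzyl)-1-thio-β-D-gluco-hept-6-enopyranoside
Product: 10 2,3-di-O-benzyl-6,7-dideoxy-4-O-(4-methoxybenzyl)-D-gluco-hept-6-enopyranose (anomeric mixture)
Conditions: N-bromosuccinimide, aqueous acetone, −20 °C, dark
Reagents that add atoms: water, O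
Why: Halonium-promoted thioglycoside hydrolysis, in which the soft sulfur is brominated well before the electron-poor monosubstituted alkene or the PMB ring and water captures the oxocarbenium ion.

Step 7
Reactants: 10 2,3-di-O-benzyl-6,7-dideoxy-4-O-(4-methoxybenzyl)-D-gluco-hept-6-enopyranose
Product: 12 1,5-anhydro-2,3-di-O-benzyl-6,7-dideoxy-4-O-(4-methoxybenzyl)-D-arabino-hepta-1,6-dienitol (5-vinyl 2-benzyloxy-D-glucal), via α-glycosyl chloride 11 (not isolated)
Conditions: MsCl, Et3N, CH2Cl2, 0 °C to rt; then DBU, reflux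
Reagents that add atoms: none
Why: Anomeric mesylation with chloride displacement gives the axial α-chloride, whose C–Cl bond is antiperiplanar to axial H2, so an E2 dehydrohalogenation of the kind used to make 2-oxyglycals from glycosyl halides gives the enol ether, with no ester or acidic site present to compete.

Step 8
Reactants: 12 1,5-anhydro-2,3-di-O-benzyl-6,7-dideoxy-4-O-(4-methoxybenzyl)-D-arabino-hepta-1,6-dienitol
Product: 13 1β,2β-bis(benzyloxy)-3α-(4-methoxybenzyloxy)cyclohex-4-ene-1α-carbaldehyde
Conditions: degassed 1,2-dichlorobenzene (0.02 M), BHT (5 mol %), base-washed sealed tube, 220 °C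
Reagents that add atoms: none
Why: On heating, 12 flips to the inverted half-chair with the C5 vinyl group axial, and the enol ether C1=C2, the ring oxygen and the C5–C6=C7 allyl unit (sugar locants) undergo a concerted suprafacial [3,3]-sigmatropic shift that joins sugar C2 to C7 (target C1–C6), breaks O–C5 (target O–C4) and releases sugar C1 as the aldehyde C7. The closest known reaction type is the thermal Claisen rearrangement of 2-vinyl-3,4-dihydro-2H-pyrans, and of 5-vinyl glycals without a 2-substituent, to cyclohexenecarbaldehydes. The six-membered carbocycle is closed pericyclically through a bicyclo[2.2.2]octadiene-like boat array, because the two-carbon tether (sugar C3–C4) rules out a chair array. The only new stereocentre, quaternary C1, is fixed by the sugar C5 stereocentre, since the vinyl terminus can reach the enol carbon only from the pyran face that carries it; this leaves O1 cis to O2 and C7 trans to it, while C2 and C3 are spectators. The sigmatropic path must outrun acid-triggered Ferrier-type ionisation at sugar C3 and homolytic O-to-C benzyl migration, and this is addressed by ether-only protection, base-washed glass, a radical inhibitor and exclusion of air. The 2-benzyloxy group crowds the bond-forming carbon but also raises the donor strength of the enol ether, and its allylic strain against the 3-O-benzyl group favours the reactive all-axial conformer.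

Step 9
Reactants: 13 1β,2β-bis(benzyloxy)-3α-(4-methoxybenzyloxy)cyclohex-4-ene-1α-carbaldehyde
Product: 14 [1β,2β-bis(benzyloxy)-3α-(4-methoxybenzyloxy)cyclohex-4-en-1α-yl]methanol
Conditions: NaBH4, MeOH–CH2Cl2, 0 °C
Reagents that add atoms: none
Why: Borohydride reduction of a non-enolisable aldehyde that touches no stereocentre.

Step 10
Reactants: 14 [1β,2β-bis(benzyloxy)-3α-(4-methoxybenzyloxy)cyclohex-4-en-1α-yl]methanol
Product: 15 1β,2β-bis(benzyloxy)-1α-(hydroxymethyl)cyclohex-4-en-3α-ol
Conditions: DDQ, CH2Cl2–pH 7 buffer, 0 °C to rt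
Reagents that add atoms: none
Why: Oxidative PMB cleavage, in which DDQ abstracts hydride only from the electron-rich benzylic position and water hydrolyses the resulting oxocarbenium ion, leaving the plain benzyl ethers and the alkene untouched.

Step 11
Reactants: 15 1β,2β-bis(benzyloxy)-1α-(hydroxymethyl)cyclohex-4-en-3α-ol; 16 benzoyl chloride
Product: 17 3α-benzoyloxy-1α-benzoyloxymethyl-1β,2β-bis(benzyloxy)cyclohex-4-ene
Conditions: BzCl, pyridine, DMAP (cat.), 0 °C to rt
Reagents that add atoms: benzoyl chloride (16), O=C(Cl)c1ccccc1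
Why: DMAP-catalysed esterification installs both target benzoates in one operation, on the only two free hydroxyls.

Step 12
Reactants: 17 3α-benzoyloxy-1α-benzoyloxymethyl-1β,2β-bis(benzyloxy)cyclohex-4-ene
Product: 18 3α-benzoyloxy-1α-benzoyloxymethylcyclohex-4-ene-1β,2β-diol
Conditions: BCl3, pentamethylbenzene, CH2Cl2, −78 °C; MeOH quench
Reagents that add atoms: none
Why: Lewis-acid benzyl ether cleavage with a cation scavenger breaks the benzylic C–O bonds while sparing alkene and esters, and it is done at this stage because C1 is not yet allylic, so its tertiary C–O bond is not at risk.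

Step 13
Reactants: 18 3α-benzoyloxy-1α-benzoyloxymethylcyclohex-4-ene-1β,2β-diol
Product: 19 3α-benzoyloxy-1α-benzoyloxymethyl-4β,5β-epoxycyclohexane-1β,2β-diol
Conditions: VO(acac)2 (cat.), tBuOOH (decane), CH2Cl2, rt to 40 °C
Reagents that add atoms: tert-butyl hydroperoxide, CC(C)(C)OO
Why: Hydroxyl-directed vanadium-catalysed epoxidation, in which the tertiary C1 hydroxyl (axial on the β face and homoallylic to C5, as in cyclohex-3-enol) binds the metal alkylperoxide and delivers oxygen to the β face of C4=C5, setting C4 and the transient C5 centre.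

Step 14
Reactants: 19 3α-benzoyloxy-1α-benzoyloxymethyl-4β,5β-epoxycyclohexane-1β,2β-diol
Product: 22 1α-benzoyloxymethyl-3α-benzoyloxycyclohex-5-ene-1β,2β,4β-triol (target), via hydroxy selenide 20 (not isolated), via selenoxide 21 (not isolated)
Conditions: PhSeSePh, NaBH4, EtOH, 0 °C; then 19 in THF, 0 °C to rt; then 30% H2O2, THF, 0 °C to rt
Reagents that add atoms: none
Why: Epoxide-to-allylic-alcohol transposition by selenolate SN2 opening and selenoxide syn elimination, in which the soft selenolate should attack C5 from the α face (C5 adjoins the C6 methylene, whereas C4 is deactivated and screened by the neighbouring α-benzoate), the β C4–O bond is left untouched, and the selenoxide takes the syn α-hydrogen of C6 because elimination toward a carbinol carbon is disfavoured, placing the alkene at C5=C6.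

Compound list
1 | phenyl 1-thio-β-D-glucopyranoside | OC[C@H]1O[C@@H](Sc2ccccc2)[C@H](O)[C@@H](O)[C@@H]1O | starting material
2 | 4-methoxybenzaldehyde dimethyl acetal | COc1ccc(C(OC)OC)cc1 | starting material
3 | phenyl 4,6-O-[(R)-4-methoxybenzylidene]-1-thio-β-D-glucopyranoside | COc1ccc(cc1)[C@@H]1OC[C@H]2O[C@@H](Sc3ccccc3)[C@H](O)[C@@H](O)[C@@H]2O1 | intermediate
4 | benzyl bromide | BrCc1ccccc1 | starting material
5 | phenyl 2,3-di-O-benzyl-4,6-O-[(R)-4-methoxybenzylidene]-1-thio-β-D-glucopyranoside | COc1ccc(cc1)[C@@H]1OC[C@H]2O[C@@H](Sc3ccccc3)[C@H](OCc3ccccc3)[C@@H](OCc3ccccc3)[C@@H]2O1 | intermediate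
6 | phenyl 2,3-di-O-benzyl-4-O-(4-methoxybenzyl)-1-thio-β-D-glucopyranoside | OC[C@H]1O[C@@H](Sc2ccccc2)[C@H](OCc2ccccc2)[C@@H](OCc2ccccc2)[C@@H]1OCc1ccc(OC)cc1 | intermediate
7 | phenyl 2,3-di-O-benzyl-4-O-(4-methoxybenzyl)-1-thio-β-D-gluco-hexodialdo-1,5-pyranoside | O=C[C@H]1O[C@@H](Sc2ccccc2)[C@H](OCc2ccccc2)[C@@H](OCc2ccccc2)[C@@H]1OCc1ccc(OC)cc1 | intermediate
8 | methyltriphenylphosphonium bromide | C[P+](c1ccccc1)(c1ccccc1)c1ccccc1.[Br-] | starting material
9 | phenyl 2,3-di-O-benzyl-6,7-dideoxy-4-O-(4-methoxybenzyl)-1-thio-β-D-gluco-hept-6-enopyranoside | C=C[C@H]1O[C@@H](Sc2ccccc2)[C@H](OCc2ccccc2)[C@@H](OCc2ccccc2)[C@@H]1OCc1ccc(OC)cc1 | intermediate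
10 | 2,3-di-O-benzyl-6,7-dideoxy-4-O-(4-methoxybenzyl)-D-gluco-hept-6-enopyranose (anomeric mixture) | C=C[C@H]1OC(O)[C@H](OCc2ccccc2)[C@@H](OCc2ccccc2)[C@@H]1OCc1ccc(OC)cc1 | intermediate
11 | 2,3-di-O-benzyl-6,7-dideoxy-4-O-(4-methoxybenzyl)-α-D-gluco-hept-6-enopyranosyl chloride | C=C[C@H]1O[C@H](Cl)[C@H](OCc2ccccc2)[C@@H](OCc2ccccc2)[C@@H]1OCc1ccc(OC)cc1 | intermediate
12 | 1,5-anhydro-2,3-di-O-benzyl-6,7-dideoxy-4-O-(4-methoxybenzyl)-D-arabino-hepta-1,6-dienitol | C=C[C@H]1OC=C(OCc2ccccc2)[C@@H](OCc2ccccc2)[C@@H]1OCc1ccc(OC)cc1 | intermediate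
13 | 1β,2β-bis(benzyloxy)-3α-(4-methoxybenzyloxy)cyclohex-4-ene-1α-carbaldehyde | O=C[C@@]1(OCc2ccccc2)CC=C[C@@H](OCc2ccc(OC)cc2)[C@@H]1OCc1ccccc1 | intermediate
14 | [1β,2β-bis(benzyloxy)-3α-(4-methoxybenzyloxy)cyclohex-4-en-1α-yl]methanol | OC[C@@]1(OCc2ccccc2)CC=C[C@@H](OCc2ccc(OC)cc2)[C@@H]1OCc1ccccc1 | intermediate
15 | 1β,2β-bis(benzyloxy)-1α-(hydroxymethyl)cyclohex-4-en-3α-ol | OC[C@@]1(OCc2ccccc2)CC=C[C@@H](O)[C@@H]1OCc1ccccc1 | intermediate
16 | benzoyl chloride | O=C(Cl)c1ccccc1 | starting material
17 | 3α-benzoyloxy-1α-benzoyloxymethyl-1β,2β-bis(benzyloxy)cyclohex-4-ene | O=C(OC[C@@]1(OCc2ccccc2)CC=C[C@@H](OC(=O)c2ccccc2)[C@@H]1OCc1ccccc1)c1ccccc1 | intermediate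
18 | 3α-benzoyloxy-1α-benzoyloxymethylcyclohex-4-ene-1β,2β-diol | O=C(OC[C@@]1(O)CC=C[C@@H](OC(=O)c2ccccc2)[C@@H]1O)c1ccccc1 | intermediate
19 | 3α-benzoyloxy-1α-benzoyloxymethyl-4β,5β-epoxycyclohexane-1β,2β-diol | O=C(OC[C@@]1(O)C[C@@H]2O[C@@H]2[C@@H](OC(=O)c2ccccc2)[C@@H]1O)c1ccccc1 | intermediate
20 | 3α-benzoyloxy-1α-benzoyloxymethyl-5α-phenylselanylcyclohexane-1β,2β,4β-triol | O=C(OC[C@@]1(O)C[C@@H]([Se]c2ccccc2)[C@H](O)[C@@H](OC(=O)c2ccccc2)[C@@H]1O)c1ccccc1 | intermediate
21 | selenoxide of 20 (configuration at selenium undefined) | O=C(OC[C@@]1(O)C[C@@H]([Se](=O)c2ccccc2)[C@H](O)[C@@H](OC(=O)c2ccccc2)[C@@H]1O)c1ccccc1 | intermediate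
22 | 1α-benzoyloxymethyl-3α-benzoyloxycyclohex-5-ene-1β,2β,4β-triol | O=C(OC[C@@]1(O)C=C[C@H](O)[C@@H](OC(=O)c2ccccc2)[C@@H]1O)c1ccccc1 | target

Total step count: 14. Longest linear sequence: 14 steps (from 1).

Steps most likely to fail

Step 8 (thermal Claisen rearrangement).
- Risk: the fully substituted bond-forming carbon may push the required temperature into the range where other processes consume the glycal first. These are ionisation at sugar C3, homolytic benzyl migration from O2 to carbon, and polymerisation of the diene.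
- Fallback: the same bond is made at the lactone oxidation level, where a silyloxy donor on the vinyl ether carbon lowers the barrier strongly (Ireland–Claisen rearrangement of a lactone silyl ketene acetal). It sets out from hemiacetal 10, which Dess–Martin periodinane oxidises to 2,3-di-O-benzyl-6,7-dideoxy-4-O-(4-methoxybenzyl)-D-gluco-hept-6-enono-1,5-lactone F1. Enolisation with LiN(iPr)2 in the presence of TBSCl at −78 °C (internal quench, to outrun β-elimination of the 3-benzyloxy group) gives the cyclic tert-butyldimethylsilyl ketene acetal F2. On warming in toluene this should pass through the same boat array to tert-butyldimethylsilyl 1β,2β-bis(benzyloxy)-3α-(4-methoxybenzyloxy)cyclohex-4-ene-1α-carboxylate F3. LiAlH4 reduces the silyl ester directly to alcohol 14, where the route is rejoined.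

Step 14 (epoxide opening and elimination).
- Risk: the trans-diaxial preference of the more stable half-chair of 19 opposes the polar and steric preference for C5, so part of the selenolate may attack C4. The mildly basic medium may also move benzoyl groups among O2, O3 and O4.
- Fallback: C4 is set by carbonyl reduction instead of by epoxide opening, with O1 and O2 kept as benzyl ethers. It sets out from 17. mCPBA should attack mainly the α face, since the β face carries the axial O1 benzyl group, giving the 4α,5α-epoxide F4, in which polar and trans-diaxial preferences both point to C5. PhSeSePh/NaBH4 then gives the 5β-phenylselanyl-4α-ol F5. H2O2 converts it through the selenoxide F6 into the 4α-allylic alcohol F7. Dess–Martin oxidation gives the cyclohex-5-en-4-one F8; any β-epoxide that opened at C5 converges on this same enone. Luche reduction (NaBH4, CeCl3·7H2O, MeOH) with axial hydride delivery from the α face should give the pseudo-equatorial 4β-alcohol F9. BCl3 with pentamethylbenzene at −78 °C then returns to the route at target 22.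

Step 7 (anomeric elimination).
- Risk: the base may substitute at the anomeric carbon of the reactive chloride instead of removing H2, and the acid-labile enol ether may hydrolyse or ionise during isolation.
- Fallback: the base-induced anti elimination is replaced by a neutral intramolecular syn elimination. It sets out from 10, again through chloride 11. The chloride is displaced with inversion by PhSeSePh/NaBH4 to give the phenyl 1-seleno-β-glycoside F10, whose selenium is cis to H2. Oxidation with mCPBA at −78 °C gives the glycosyl selenoxide F11, which on warming with iPr2NH loses the selenenic acid and returns to the route at glycal 12.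

Further compounds
F1 | step 8 | 2,3-di-O-benzyl-6,7-dideoxy-4-O-(4-methoxybenzyl)-D-gluco-hept-6-enono-1,5-lactone | C=C[C@H]1OC(=O)[C@H](OCc2ccccc2)[C@@H](OCc2ccccc2)[C@@H]1OCc1ccc(OC)cc1
F2 | step 8 | cyclic tert-butyldimethylsilyl ketene acetal of F1 | C=C[C@H]1OC(O[Si](C)(C)C(C)(C)C)=C(OCc2ccccc2)[C@@H](OCc2ccccc2)[C@@H]1OCc1ccc(OC)cc1
F3 | step 8 | tert-butyldimethylsilyl 1β,2β-bis(benzyloxy)-3α-(4-methoxybenzyloxy)cyclohex-4-ene-1α-carboxylate | CC(C)(C)[Si](C)(C)OC(=O)[C@@]1(OCc2ccccc2)CC=C[C@@H](OCc2ccc(OC)cc2)[C@@H]1OCc1ccccc1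
F4 | step 14 | 3α-benzoyloxy-1α-benzoyloxymethyl-1β,2β-bis(benzyloxy)-4α,5α-epoxycyclohexane | O=C(OC[C@@]1(OCc2ccccc2)C[C@H]2O[C@H]2[C@@H](OC(=O)c2ccccc2)[C@@H]1OCc1ccccc1)c1ccccc1
F5 | step 14 | 3α-benzoyloxy-1α-benzoyloxymethyl-1β,2β-bis(benzyloxy)-5β-phenylselanylcyclohexan-4α-ol | O=C(OC[C@@]1(OCc2ccccc2)C[C@H]([Se]c2ccccc2)[C@@H](O)[C@@H](OC(=O)c2ccccc2)[C@@H]1OCc1ccccc1)c1ccccc1
F6 | step 14 | selenoxide of F5 | O=C(OC[C@@]1(OCc2ccccc2)C[C@H]([Se](=O)c2ccccc2)[C@@H](O)[C@@H](OC(=O)c2ccccc2)[C@@H]1OCc1ccccc1)c1ccccc1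
F7 | step 14 | 3α-benzoyloxy-1α-benzoyloxymethyl-1β,2β-bis(benzyloxy)cyclohex-5-en-4α-ol | O=C(OC[C@@]1(OCc2ccccc2)C=C[C@@H](O)[C@@H](OC(=O)c2ccccc2)[C@@H]1OCc1ccccc1)c1ccccc1
F8 | step 14 | 3α-benzoyloxy-1α-benzoyloxymethyl-1β,2β-bis(benzyloxy)cyclohex-5-en-4-one | O=C(OC[C@@]1(OCc2ccccc2)C=CC(=O)[C@@H](OC(=O)c2ccccc2)[C@@H]1OCc1ccccc1)c1ccccc1
F9 | step 14 | 3α-benzoyloxy-1α-benzoyloxymethyl-1β,2β-bis(benzyloxy)cyclohex-5-en-4β-ol | O=C(OC[C@@]1(OCc2ccccc2)C=C[C@H](O)[C@@H](OC(=O)c2ccccc2)[C@@H]1OCc1ccccc1)c1ccccc1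
F10 | step 7 | phenyl 2,3-di-O-benzyl-6,7-dideoxy-4-O-(4-methoxybenzyl)-1-seleno-β-D-gluco-hept-6-enopyranoside | C=C[C@H]1O[C@@H]([Se]c2ccccc2)[C@H](OCc2ccccc2)[C@@H](OCc2ccccc2)[C@@H]1OCc1ccc(OC)cc1
F11 | step 7 | selenoxide of F10 | C=C[C@H]1O[C@@H]([Se](=O)c2ccccc2)[C@H](OCc2ccccc2)[C@@H](OCc2ccccc2)[C@@H]1OCc1ccc(OC)cc1
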